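The south-east run, with 0.78 M of partner, and the north-east run, with 0.27 M, show you how a racemate behaves here. The racemate also gives you the zero of the scale: what you want to know is how far above an excess of nil each new flask still stands at the end.

common to all: left-handed substrate 0.40 M; right-handed substrate 0.40 M; free catalyst 20 mM; racemization catalyst 0.40 mM

| charge | partner | remark | time |
|---|---|---|---|
| north-east | 0.27 M | run made earlier |  |
| south-east | 0.78 M | run made earlier |  |
| autumn | 0.880 M |  | 2.5 min |
| dusk | 0.400 M |  | 2.5 min |

| run | time / s | right-handed substrate / % | left-handed substrate / % |
|---|---|---|---|
| north-east | 10.0 | 47.6 | 46.3 |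
| north-east | 20.0 | 47.5 | 46.5 |
| north-east | 40.0 | 46.4 | 47.1 |
| north-east | 50.0 | 45.8 | 45.8 |
| north-east | 80.0 | 45.6 | 45.9 |
| south-east | 15.0 | 44.9 | 43.2 |
| south-east | 30.0 | 43.8 | 42.4 |
| south-east | 50.0 | 43.5 | 42.7 |
| south-east | 60.0 | 42.8 | 41.7 |
| south-east | 80.0 | 43.0 | 41.9 |

(readings scatter by 0.5 percentage points)

- free catalyst is single-handed; left-handed substrate and right-handed substrate are mirror images of each other, charged as a racemate, each of them at the stated concentration
- what was read earlier has a scatter of 0.5 percentage points, one standard deviation
- an excess is the difference of the two amounts in percent of their sum
- an excess is below zero if the other one leads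

* which one finishes higher in excess of right-handed substrate over left-handed substrate among what is left of the two ("neither" within 2 percentage points) (autumn / dusk / neither)
* excess of right-handed substrate over left-handed substrate among what is left of the two at the end, autumn
* excess of right-handed substrate over left-handed substrate among what is left of the two at the end, dusk

Take the south-east run in slow motion. In the first instants the substrates go quickly: by 15.0 s the readings show 11.9 % consumed, and right-handed substrate leads by 1.93 %, so left-handed substrate is reacting faster. Then consumption slows, reaching 15.1 % by 80.0 s, and from there you watch the racemization catalyst, charged at 0.40 mM, draw the lead back towards zero. With that catalyst constant, I treat the fall as pseudo-first-order. The lead reads 1.30 % at 80.0 s, which gives my quantity, the excess half-life, the time in which the lead over the racemate halves once consumption has slowed: 113 s. This is a rough reading, since each value scatters by 0.5 percentage points, and the north-east run already stands at −0.328 % at its last reading, so I take it as the slow end.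

The time asked, 2.5 min, is longer than this half-life. Counting 1.19 half-lives from that first lead, I reach a ceiling of 0.844 % for autumn and dusk alike. That is below the margin of 2 points, so I expect neither to finish higher.

The forecast also says neither, with 1 % for autumn, higher than my ceiling, and 0.2 % for dusk. Its ground: “Even without racemization, the two would differ by only about 1 point”.

The flasks give neither, with 0 % in autumn and 0 % in dusk, so the forecast held.

    free catalyst → spent catalyst (k = 0.0310 s⁻¹)
    2 partner → self-condensation product (k = 0.110 L mol⁻¹ s⁻¹)
    left-handed substrate + racemization catalyst ⇌ right-handed substrate + racemization catalyst, rate k3*[racemization catalyst]*[left-handed substrate] forward; the back reaction follows from the equilibrium constant (k = 74.0 L mol⁻¹ s⁻¹)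
    partner → decomposed reagent (k = 0.0170 s⁻¹)
    partner + free catalyst + left-handed substrate → free catalyst + left-handed product (k = 2.00 L² mol⁻² s⁻¹)
    partner + free catalyst + right-handed substrate → free catalyst + right-handed product (k = 0.960 L² mol⁻² s⁻¹)

Autumn has come to rest in its excess, which stands below the ceiling. At 25.0 min the excess is 0 %. Left-handed substrate stays at 42.1 % and right-handed product at 5.27 %. What still moves is a small tail: partner goes from 0.501 % to 0 %, free catalyst from 0.956 % to 0 %, and decomposed reagent rises from 0.161 M to 0.166 M.

Now take dusk with 0.012 M of free catalyst. Its racemization catalyst is unchanged, so you count the same 1.19 half-lives and the same ceiling of 0.844 %. The computed flask gives 0 %, with left-handed substrate and right-handed substrate at 46.7 % and 46.7 %.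

The runs were generated by integration on assumed constants; the scatter is artificial.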